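Atom numbering used throughout: ring carbons C1–C10, C11–C13 for the lactone/acrylate carbons (C13 = exocyclic CH2), C14 and C15 for the methyls on C10 and C4, O6/O8/O9 for the oxygens on C6/C8/C9.

## Analysis of the target

The target is a germacranolide: a ten-membered carbocycle (C1–C10) with two Z trisubstituted alkenes, C1=C10 and C4=C5, fused trans at C6/C7 to an α-methylene-γ-butyrolactone (O6–C12(=O)–C11(=C13H2)–C7). The ring carries five stereocentres, C3 (S, acetate), C6 (R), C7 (S), C8 (S, epoxy ester) and C9 (R, free hydroxyl). C6–C9 are contiguous, with O6 trans to C11 and with C11, O8 and O9 all cis. C3 sits apart between the two alkenes. The C8 ester adds two more centres, (2S,3R), in a 2,3-dimethyloxirane-2-carboxylate whose methyls are cis, i.e. the epoxide of tiglic acid. The sensitive groups are the methylene lactone (a Michael acceptor), the glycidic ester (acid and fluoride), the allylic acetate, the cis 8-acyloxy-9-hydroxy pair (acyl shift) and both Z alkenes. The difficulty is the medium ring itself (transannular strain, entropy of closure) together with four contiguous centres on a mobile ring and four oxygens that must end up differently substituted. The strategy rests on one feature: C7 bears the C11=C13 methylene and is bonded to oxygenated C8, so C8(O)–C7–C11=C13 is a homoallylic alcohol. With C9 as a ketone this is the product of a [2,3] shift of a C8 enolate across an O8–C13–C11=C7 allyl ether, and reconnecting O8 to C13 turns the strained ten-membered carbocycle into a relaxed thirteen-membered ether.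

## Retrosynthetic reasoning

**34 to 33 (C9–H).** The C9 carbinol is taken back to the enone 33. The C9 carbonyl is what makes C8 acidic in the key step, so it is kept to the very end and removed by a Luche reduction. That reduction has to be 1,2-selective and has to place O9 cis to O8.

**33 to 32 to 30 (O3–acetyl, O6–C12).** The acetate is cut to the free C3 alcohol 32 and the lactone C–O bond is cut to the bis-silyl ether methyl ester 30 (through 31). Carrying C3 as a silyl ether instead of the acetate removes an enolisable ester and a good leaving group from the base-mediated key step. It costs one acetylation on 32, where C3–OH is the only free hydroxyl.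

**30 to 24 + 28 (O8–acyl).** The epoxy ester is cut at the acyl–oxygen bond. O8 must be acylated before O6 is released, because O6 and O8 are both γ to C12 and either could lactonise. Acid 28 goes back through epoxy alcohol 27 and allylic alcohol 26 to tiglic acid 25. A Sharpless epoxidation sets both epoxide centres.

**24 to 22 (C7–C8 cut, O8–C13 reconnected; key step).** This is the retro-[2,3]-Wittig step. Cutting here removes the ten-membered ring, the exocyclic methylene and two stereocentres at once. Forward, the C8 enolate 23 of ketone 22 has to bond to C7 rather than rearrange otherwise, on the face of C7 anti to the C6 silyloxy group and with C9 exo.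

**22 to 21 to 20 (C9–C10).** The thirteen-membered ring is opened at the sp2–sp3 bond next to the carbonyl. This gives the Z vinyl iodide/aldehyde 20 for a Nozaki–Hiyama–Kishi closure, followed by oxidation of the epimeric alcohols 21. The geometry of C1=C10 is fixed in the iodide and the new carbinol centre is erased, so the ring closure carries no stereochemical burden.

**20 to 19 to 17 + 18 (O8–C13).** The ether is made intermolecularly from the allylic bromide 17 and ethane-1,2-diol 18, then oxidised. Done between two molecules, the regiochemistry can be forced with an excess of 18 instead of being left to a macrocyclisation.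

**17 to 16 to 14 + 15 (C7–C11).** The 2-(bromomethyl)enoate is the SN2′ product of the Baylis–Hillman adduct 16 of aldehyde 14 and methyl acrylate 15. The SN2′ step sets the C7=C11 geometry (C6 cis to C13), which the key step needs.

**14 to 13 to 12 to 11 (O6/O7 differentiation).** The α-silyloxy aldehyde comes from the bis-silyl ether 13 of diol 12 by selective oxidation of the primary silyl ether. Diol 12 comes from acetonide 11.

**11 to 10 (C1=C10).** The Z 2-iodoalkene is cut to aldehyde 10. A Stork–Zhao iodo-olefination brings in C10, C14 and the iodine with the iodine cis to C2.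

**10 to 9 to 8 to 5 + 6 (C2–C3).** The β-silyloxy aldehyde goes back to the acetate aldol adduct 8 of enal 5 with the chiral N-acetyl thiazolidinethione 6. The auxiliary sets C3 and is removed reductively at the aldehyde oxidation level.

**5 to 4 to 3 to 1 + 2 (C4=C5).** The Z enal comes from the Still–Gennari enoate 3 of (S)-glyceraldehyde acetonide 1 and phosphonate 2. With the aldehyde carbon of 1 becoming C5 and its CH2O carbon becoming C7, it is the (S)-enantiomer of 1 that gives (6R).

## Alternatives that were turned down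

Alternative 1: The lactone O–C6 bond and the O–C3 bond of the acetate are disconnected together, leading from A1 to a ten-membered ring with a C3=C4–C5=C6 diene and a free C12 acid. Forward, Pd(OAc)2 with benzoquinone in acetic acid would add the carboxylate to C6 and deliver acetate to C3 of the resulting π-allyl, leaving C4=C5. In its favour, one late step installs lactone and acetate without protecting groups, and A1 already has O8 and O9 differentiated, so no late ketone reduction is needed. On those two points it is stronger than the chosen route, which needs a desilylation, an acetylation and a Luche reduction. Against it, the step closes only the five-membered ring; the ten-membered triene with C7–C9 set must be made first, and that is the hard part of the molecule. The 1,4-oxidation is reliable on small cyclic dienes held s-cis. In a cyclodecatriene the diene need not be planar, the π-allyl geometry decides whether C4=C5 comes out Z, acetate may attack C5, and divalent palladium can also engage C1=C10 and the acrylate. The chosen strategy instead spends its key step on the ring and on C7/C8.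

Alternative 2: The C3–C4 bond is disconnected. Forward, CrCl2 with catalytic NiCl2 would convert a Z vinyl iodide at C4 into a vinylchromium unit that adds to a C3 aldehyde in the same chain and closes the ten-membered ring to A2. In its favour are the tolerance and predictability of the coupling, which as a reaction type is more certain than an enolate sigmatropic shift, and the retention of alkene geometry. Against it, this is a direct medium-ring closure with its full entropic and transannular cost. The new C3 carbinol has no evident bias and may need correction. All four contiguous centres C6–C9 must be built on an open chain beforehand. A2 also carries C12 as a silyl-protected allylic alcohol, so oxidation and lactonisation remain. The chosen route uses the same coupling where it is easy (a thirteen-membered ring, carbinol oxidised away) and lets the contraction create C7 and C8.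

Alternative 3: The C6–C7 bond is disconnected with a temporary C4–C9 bond reconnected, so A3 derives from a cis-1,2-dialkenylcyclohexenol (ring A). Forward, the potassium alkoxide would undergo an anionic oxy-Cope shift, expanding ring A to the ten-membered C9 ketone. In its favour, it avoids medium-ring closure as the chosen route does (equal on that point), it is driven by enolate formation, it transfers stereochemistry through a chair to C6/C7, and the Z C1=C10 alkene is inherited from the six-membered ring for free, which is better than the iodo-olefination needed here. Against it, A3 has no oxygen on C8 and only a 2-silyloxyethyl chain on C7. The C8 hydroxyl would need a stereoselective α-oxidation on the flexible ring, and the side chain would need oxidation, lactonisation and α-methylenation. The substrate also needs a quaternary C4 next to a tertiary carbinol, and the C4=C5 geometry depends on one specific transition-state shape. The [2,3] shift delivers the C8 oxygen, the C9 carbonyl and the finished methylene unit in the same step.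

Key step: step 17

Remark on the chemistry: the acetate aldol of 6 (step 4) is assumed to follow the chelated chair model of chlorotitanium enolates of N-acyl thiazolidinethiones formed with one equivalent of amine; should the opposite sense be found, the enantiomer of 6 would be used with no other change.
Remark on the chemistry: (S)-glyceraldehyde acetonide 1 is taken as a commercial chiral-pool aldehyde.

## Route

Step 1
Reactants: 1 (4S)-2,2-dimethyl-1,3-dioxolane-4-carbaldehyde; 2 ethyl 2-[bis(2,2,2-trifluoroethoxy)phosphoryl]propanoate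
Product: 3 ethyl (2Z)-3-[(4R)-2,2-dimethyl-1,3-dioxolan-4-yl]-2-methylprop-2-enoate
Conditions: 2, KHMDS, 18-crown-6, THF, −78 °C; then 1
Reagents that add atoms: none
Why: Still–Gennari olefination; the electron-poor phosphonate with a dissociated potassium counter-ion eliminates before the adducts equilibrate, so the Z trisubstituted enoate (C3 cis to C6) should form, and C6 comes unchanged from 1.

Step 2
Reactants: 3 ethyl (2Z)-3-[(4R)-2,2-dimethyl-1,3-dioxolan-4-yl]-2-methylprop-2-enoate
Product: 4 (2Z)-3-[(4R)-2,2-dimethyl-1,3-dioxolan-4-yl]-2-methylprop-2-en-1-ol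
Conditions: DIBAL-H, CH2Cl2, −78 °C
Reagents that add atoms: none
Why: 1,2-Reduction of the enoate by an aluminium hydride; the acetonide and the alkene geometry are not affected.

Step 3
Reactants: 4 (2Z)-3-[(4R)-2,2-dimethyl-1,3-dioxolan-4-yl]-2-methylprop-2-en-1-ol
Product: 5 (2Z)-3-[(4R)-2,2-dimethyl-1,3-dioxolan-4-yl]-2-methylprop-2-enal
Conditions: MnO2, CH2Cl2, rt
Reagents that add atoms: none
Why: Allylic oxidation on neutral MnO2, chosen because the Z enal isomerises under acid or base; it should be used at once.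

Step 4
Reactants: 5 (2Z)-3-[(4R)-2,2-dimethyl-1,3-dioxolan-4-yl]-2-methylprop-2-enal; 6 1-[(4R)-4-benzyl-2-sulfanylidene-1,3-thiazolidin-3-yl]ethan-1-one
Product: 8 (3S,4Z)-1-[(4R)-4-benzyl-2-sulfanylidene-1,3-thiazolidin-3-yl]-5-[(4R)-2,2-dimethyl-1,3-dioxolan-4-yl]-3-hydroxy-4-methylpent-4-en-1-one, via titanium enolate 7 (not isolated)
Conditions: 6, TiCl4, i-Pr2NEt, CH2Cl2, −78 → −40 °C; then 5, −78 °C
Reagents that add atoms: none
Why: Auxiliary-controlled acetate aldol addition of a chlorotitanium enolate; in the chelated Zimmerman–Traxler chair (thione sulfur on titanium) the aldehyde should add to the enolate face away from the benzyl group with its alkenyl group equatorial, which sets C3 as S.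

Step 5
Reactants: 8 (3S,4Z)-1-[(4R)-4-benzyl-2-sulfanylidene-1,3-thiazolidin-3-yl]-5-[(4R)-2,2-dimethyl-1,3-dioxolan-4-yl]-3-hydroxy-4-methylpent-4-en-1-one
Product: 9 (3S,4Z)-1-[(4R)-4-benzyl-2-sulfanylidene-1,3-thiazolidin-3-yl]-3-[(tert-butyldimethylsilyl)oxy]-5-[(4R)-2,2-dimethyl-1,3-dioxolan-4-yl]-4-methylpent-4-en-1-one
Conditions: TBSOTf, 2,6-lutidine, CH2Cl2, −78 → 0 °C
Reagents that add atoms: tert-butyldimethylsilyl trifluoromethanesulfonate, CC(C)(C)[Si](C)(C)OS(=O)(=O)C(F)(F)F
Why: Silylation of the secondary allylic alcohol with a silyl triflate and a hindered base, which prevents retro-aldol and β-elimination in the following steps.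

Step 6
Reactants: 9 (3S,4Z)-1-[(4R)-4-benzyl-2-sulfanylidene-1,3-thiazolidin-3-yl]-3-[(tert-butyldimethylsilyl)oxy]-5-[(4R)-2,2-dimethyl-1,3-dioxolan-4-yl]-4-methylpent-4-en-1-one
Product: 10 (3S,4Z)-3-[(tert-butyldimethylsilyl)oxy]-5-[(4R)-2,2-dimethyl-1,3-dioxolan-4-yl]-4-methylpent-4-enal
Conditions: DIBAL-H, CH2Cl2, −78 °C
Reagents that add atoms: none
Why: Reductive cleavage of the N-acyl thiazolidinethione; the tetrahedral aluminium adduct is stable at −78 °C and should release the aldehyde only on work-up, with the auxiliary recovered.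

Step 7
Reactants: 10 (3S,4Z)-3-[(tert-butyldimethylsilyl)oxy]-5-[(4R)-2,2-dimethyl-1,3-dioxolan-4-yl]-4-methylpent-4-enal
Product: 11 (4R)-4-[(1Z,3S,5Z)-3-[(tert-butyldimethylsilyl)oxy]-6-iodo-2-methylhepta-1,5-dien-1-yl]-2,2-dimethyl-1,3-dioxolane
Conditions: Ph3PEt+ I−, n-BuLi, THF; I2, −78 °C; NaHMDS, −20 °C; then 10, −78 °C
Reagents that add atoms: ethyltriphenylphosphonium iodide, CC[P+](c1ccccc1)(c1ccccc1)c1ccccc1.[I-]; iodine, II
Why: Stork–Zhao olefination with the α-iodoethylidene ylide; the non-stabilised ylide should react through the kinetic cis oxaphosphetane and give the Z 2-iodoalkene with iodine cis to C2, the geometry later needed for C1=C10.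

Step 8
Reactants: 11 (4R)-4-[(1Z,3S,5Z)-3-[(tert-butyldimethylsilyl)oxy]-6-iodo-2-methylhepta-1,5-dien-1-yl]-2,2-dimethyl-1,3-dioxolane
Product: 12 (2R,3Z,5S,7Z)-5-[(tert-butyldimethylsilyl)oxy]-8-iodo-4-methylnona-3,7-diene-1,2-diol
Conditions: CuCl2·2H2O, MeCN, 0 °C
Reagents that add atoms: none
Why: Lewis-acid hydrolysis of a terminal acetonide, mild enough to leave the secondary silyl ether and the allylic C6–O bond alone.

Step 9
Reactants: 12 (2R,3Z,5S,7Z)-5-[(tert-butyldimethylsilyl)oxy]-8-iodo-4-methylnona-3,7-diene-1,2-diol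
Product: 13 (2R,3Z,5S,7Z)-5-[(tert-butyldimethylsilyl)oxy]-8-iodo-4-methyl-1,2-bis[(triethylsilyl)oxy]nona-3,7-diene
Conditions: TESCl, imidazole, DMAP (cat.), CH2Cl2, 0 °C → rt
Reagents that add atoms: chlorotriethylsilane, CC[Si](CC)(CC)Cl
Why: Silylation of both hydroxyls, which sets up the selective oxidation of the primary position in the next step.

Step 10
Reactants: 13 (2R,3Z,5S,7Z)-5-[(tert-butyldimethylsilyl)oxy]-8-iodo-4-methyl-1,2-bis[(triethylsilyl)oxy]nona-3,7-diene
Product: 14 (2R,3Z,5S,7Z)-5-[(tert-butyldimethylsilyl)oxy]-8-iodo-4-methyl-2-[(triethylsilyl)oxy]nona-3,7-dienal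
Conditions: (COCl)2, DMSO, CH2Cl2, −78 → −40 °C; Et3N, −78 → 0 °C
Reagents that add atoms: none
Why: Swern oxidation of a primary triethylsilyl ether; activated DMSO should cleave only the unhindered primary silyl ether and oxidise it in the same flask, leaving both secondary silyl ethers in place.

Step 11
Reactants: 14 (2R,3Z,5S,7Z)-5-[(tert-butyldimethylsilyl)oxy]-8-iodo-4-methyl-2-[(triethylsilyl)oxy]nona-3,7-dienal; 15 methyl prop-2-enoate
Product: 16 methyl (4R,5Z,7S,9Z)-7-[(tert-butyldimethylsilyl)oxy]-3-hydroxy-10-iodo-6-methyl-2-methylidene-4-[(triethylsilyl)oxy]undeca-5,9-dienoate (both C3 epimers)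
Conditions: 15 (excess), DABCO, MeOH, 0 °C → rt
Reagents that add atoms: none
Why: Baylis–Hillman reaction; the ammonium enolate from DABCO and the acrylate adds to the activated α-silyloxy aldehyde, forming C7–C11, and the configuration of the new carbinol does not matter because it is removed in step 12.

Step 12
Reactants: 16 methyl (4R,5Z,7S,9Z)-7-[(tert-butyldimethylsilyl)oxy]-3-hydroxy-10-iodo-6-methyl-2-methylidene-4-[(triethylsilyl)oxy]undeca-5,9-dienoate
Product: 17 methyl (2Z,4R,5Z,7S,9Z)-2-(bromomethyl)-7-[(tert-butyldimethylsilyl)oxy]-10-iodo-6-methyl-4-[(triethylsilyl)oxy]undeca-2,5,9-trienoate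
Conditions: NBS, Me2S, CH2Cl2, −20 → 0 °C
Reagents that add atoms: N-bromosuccinimide, O=C1CCC(=O)N1Br
Why: Corey–Kim-type activation of the carbinol followed by SN2′ attack of bromide at C13; both epimers of 16 should converge on the 2-(bromomethyl)enoate with C6 cis to C13, the usual outcome for Baylis–Hillman adducts.

Step 13
Reactants: 17 methyl (2Z,4R,5Z,7S,9Z)-2-(bromomethyl)-7-[(tert-butyldimethylsilyl)oxy]-10-iodo-6-methyl-4-[(triethylsilyl)oxy]undeca-2,5,9-trienoate; 18 ethane-1,2-diol
Product: 19 methyl (2E,4R,5Z,7S,9Z)-7-[(tert-butyldimethylsilyl)oxy]-2-[(2-hydroxyethoxy)methyl]-10-iodo-6-methyl-4-[(triethylsilyl)oxy]undeca-2,5,9-trienoate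
Conditions: 18 (excess), Ag2O, MeCN, rt, dark
Reagents that add atoms: none
Why: Silver-assisted Williamson etherification at the primary allylic carbon C13; C7 is shielded by the C6 silyl ether and attack at C13 keeps the conjugated trisubstituted enoate, so the SN2 ether should prevail, and the excess diol prevents double alkylation.

Step 14
Reactants: 19 methyl (2E,4R,5Z,7S,9Z)-7-[(tert-butyldimethylsilyl)oxy]-2-[(2-hydroxyethoxy)methyl]-10-iodo-6-methyl-4-[(triethylsilyl)oxy]undeca-2,5,9-trienoate
Product: 20 methyl (2E,4R,5Z,7S,9Z)-7-[(tert-butyldimethylsilyl)oxy]-10-iodo-6-methyl-2-[(2-oxoethoxy)methyl]-4-[(triethylsilyl)oxy]undeca-2,5,9-trienoate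
Conditions: Dess–Martin periodinane, NaHCO3, CH2Cl2, 0 °C → rt
Reagents that add atoms: none
Why: Dess–Martin oxidation of the primary alcohol to the α-alkoxy aldehyde under buffered, non-basic conditions.

Step 15
Reactants: 20 methyl (2E,4R,5Z,7S,9Z)-7-[(tert-butyldimethylsilyl)oxy]-10-iodo-6-methyl-2-[(2-oxoethoxy)methyl]-4-[(triethylsilyl)oxy]undeca-2,5,9-trienoate
Product: 21 methyl (3E,5R,6Z,8S,10Z)-8-[(tert-butyldimethylsilyl)oxy]-12-hydroxy-7,11-dimethyl-5-[(triethylsilyl)oxy]-1-oxacyclotrideca-3,6,10-triene-3-carboxylate (both C12 epimers)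
Conditions: CrCl2, NiCl2 (cat.), DMSO/THF, rt, 0.002 M
Reagents that add atoms: none
Why: Nozaki–Hiyama–Kishi macrocyclisation; zerovalent nickel inserts into the C–I bond with retention, the vinyl group passes to trivalent chromium and adds only to the aldehyde, forming C9–C10 and the thirteen-membered ring. The new carbinol centre is oxidised away in step 16.

Step 16
Reactants: 21 methyl (3E,5R,6Z,8S,10Z)-8-[(tert-butyldimethylsilyl)oxy]-12-hydroxy-7,11-dimethyl-5-[(triethylsilyl)oxy]-1-oxacyclotrideca-3,6,10-triene-3-carboxylate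
Product: 22 methyl (3E,5R,6Z,8S,10Z)-8-[(tert-butyldimethylsilyl)oxy]-7,11-dimethyl-12-oxo-5-[(triethylsilyl)oxy]-1-oxacyclotrideca-3,6,10-triene-3-carboxylate
Conditions: Dess–Martin periodinane, NaHCO3, CH2Cl2, rt
Reagents that add atoms: none
Why: Dess–Martin oxidation of the allylic alcohol to the enone; both epimers give the same ketone.

Step 17
Reactants: 22 methyl (3E,5R,6Z,8S,10Z)-8-[(tert-butyldimethylsilyl)oxy]-7,11-dimethyl-12-oxo-5-[(triethylsilyl)oxy]-1-oxacyclotrideca-3,6,10-triene-3-carboxylate
Product: 24 methyl 2-[(1R,2R,3Z,5S,7Z,10S)-5-[(tert-butyldimethylsilyl)oxy]-10-hydroxy-4,8-dimethyl-9-oxo-2-[(triethylsilyl)oxy]cyclodeca-3,7-dien-1-yl]prop-2-enoate, via lithium enolate 23 (not isolated)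
Conditions: LiHMDS, THF, −78 → −40 °C; AcOH, −78 °C
Reagents that add atoms: none
Why: Deprotonation at C8, the only enolisable α-position of the C9 ketone, should give the lithium-chelated enolate 23, whose C8 terminus bonds to C7 of the O8–C13–C11=C7 allyl ether through a five-membered envelope while O8–C13 breaks and C11=C13 forms, a [2,3]-Wittig shift. The closest known reactions are the [2,3]-Wittig rearrangement of α-allyloxy ketone and ester enolates and the [2,3]-Wittig ring contraction of thirteen-membered allylic ethers to cyclodecenols. The ten-membered carbocycle is closed by transannular contraction and not end to end: C7 and C8 are already held apart by only O8–C13–C11, so little medium-ring entropy is paid, and because the shift is concerted (at its polar limit a Michael addition to the enoate followed by loss of the β-alkoxide) the formally 5-endo geometry is no obstacle. C8 is controlled by the allyl geometry: C6 is cis to C13 on C7=C11, and with the enolate carbon C9 in the usual exo position, turned away from C11 and its ester, the envelope should place C11 and O8 cis on the new ring. C7 is controlled by C6: allylic 1,3-strain holds H6 in the plane of C7=C11 facing C13, and C8 should bond to the face anti to the C6–O(silyl) bond, the Felkin–Anh sense for a γ-silyloxy enoate, which puts C11 trans to O6. The step needs C8–C7 bonding to win over the [3,3] shift that would join C9 to C7 and over the [1,2] shift; the electron-poor enoate, which pairs the electrophilic C7 with the nucleophilic α-carbon, and the nine-membered ring the [3,3] path would have to form should secure this. It also needs the C8 alkoxide not to attack the C12 ester, for which the lithium chelate with the C9 carbonyl and the acetic acid quench at −78 °C are relied on, and it needs no γ-deprotonation at C2, which kinetic conditions and the silyl ether (not an acetate) at C3 should prevent.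

Step 18
Reactants: 25 (2E)-2-methylbut-2-enoic acid (tiglic acid)
Product: 26 (2E)-2-methylbut-2-en-1-ol
Conditions: LiAlH4, Et2O, 0 °C
Reagents that add atoms: none
Why: Hydride reduction of the carboxylic acid to the allylic alcohol without touching the trisubstituted alkene.

Step 19
Reactants: 26 (2E)-2-methylbut-2-en-1-ol
Product: 27 [(2R,3R)-2,3-dimethyloxiran-2-yl]methanol
Conditions: Ti(Oi-Pr)4 (cat.), D-(−)-diethyl tartrate (cat.), t-BuOOH, 4 Å MS, CH2Cl2, −20 °C
Reagents that add atoms: tert-butyl hydroperoxide, CC(C)(C)OO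
Why: Sharpless asymmetric epoxidation; the D-(−)-tartrate complex should deliver oxygen to the face that gives the (2R,3R) epoxide (the mirror image of the (2S,3S) epoxides obtained from E allylic alcohols with L-(+)-tartrate), and the E alkene fixes the methyls cis.

Step 20
Reactants: 27 [(2R,3R)-2,3-dimethyloxiran-2-yl]methanol
Product: 28 (2S,3R)-2,3-dimethyloxirane-2-carboxylic acid
Conditions: RuCl3·xH2O (cat.), NaIO4, CCl4/MeCN/H2O, rt
Reagents that add atoms: water, O
Why: Catalytic ruthenium tetroxide oxidation of the primary alcohol to the acid, a standard route from epoxy alcohols to glycidic acids; the descriptor at C2 changes from R to S only because the priorities change.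

Step 21
Reactants: 24 methyl 2-[(1R,2R,3Z,5S,7Z,10S)-5-[(tert-butyldimethylsilyl)oxy]-10-hydroxy-4,8-dimethyl-9-oxo-2-[(triethylsilyl)oxy]cyclodeca-3,7-dien-1-yl]prop-2-enoate; 28 (2S,3R)-2,3-dimethyloxirane-2-carboxylic acid
Product: 30 methyl 2-[(1R,2R,3Z,5S,7Z,10S)-5-[(tert-butyldimethylsilyl)oxy]-10-{[(2S,3R)-2,3-dimethyloxirane-2-carbonyl]oxy}-4,8-dimethyl-9-oxo-2-[(triethylsilyl)oxy]cyclodeca-3,7-dien-1-yl]prop-2-enoate, via mixed anhydride 29 (not isolated)
Conditions: 28, 2,4,6-trichlorobenzoyl chloride, Et3N, toluene, rt; then 24, DMAP, rt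
Reagents that add atoms: none
Why: Yamaguchi esterification; DMAP transfers the hindered epoxy acyl group from the mixed anhydride to O8, the only free hydroxyl, and the acid has no α-hydrogen to epimerise.

Step 22
Reactants: 30 methyl 2-[(1R,2R,3Z,5S,7Z,10S)-5-[(tert-butyldimethylsilyl)oxy]-10-{[(2S,3R)-2,3-dimethyloxirane-2-carbonyl]oxy}-4,8-dimethyl-9-oxo-2-[(triethylsilyl)oxy]cyclodeca-3,7-dien-1-yl]prop-2-enoate
Product: 32 (3aS,4S,6Z,9S,10Z,11aR)-9-hydroxy-6,10-dimethyl-3-methylidene-2,5-dioxo-2,3,3a,4,5,8,9,11a-octahydrocyclodeca[b]furan-4-yl (2S,3R)-2,3-dimethyloxirane-2-carboxylate, via diol ester 31 (not isolated)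
Conditions: HF·pyridine, pyridine, THF, 0 °C → rt
Reagents that add atoms: none
Why: Fluoride desilylation of both silyl ethers followed by 5-exo-trig transesterification of the C6 hydroxyl onto the C12 methyl ester under the mildly acidic conditions; O8 is already acylated, so only the trans-fused 6,12-lactone can form.

Step 23
Reactants: 32 (3aS,4S,6Z,9S,10Z,11aR)-9-hydroxy-6,10-dimethyl-3-methylidene-2,5-dioxo-2,3,3a,4,5,8,9,11a-octahydrocyclodeca[b]furan-4-yl (2S,3R)-2,3-dimethyloxirane-2-carboxylate
Product: 33 (3aS,4S,6Z,9S,10Z,11aR)-9-(acetyloxy)-6,10-dimethyl-3-methylidene-2,5-dioxo-2,3,3a,4,5,8,9,11a-octahydrocyclodeca[b]furan-4-yl (2S,3R)-2,3-dimethyloxirane-2-carboxylate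
Conditions: Ac2O, pyridine, DMAP (cat.), CH2Cl2, 0 °C
Reagents that add atoms: acetic anhydride, CC(=O)OC(C)=O
Why: Acetylation of the C3 hydroxyl, the only free hydroxyl in 32.

Step 24
Reactants: 33 (3aS,4S,6Z,9S,10Z,11aR)-9-(acetyloxy)-6,10-dimethyl-3-methylidene-2,5-dioxo-2,3,3a,4,5,8,9,11a-octahydrocyclodeca[b]furan-4-yl (2S,3R)-2,3-dimethyloxirane-2-carboxylate
Product: 34 (3aS,4S,5R,6Z,9S,10Z,11aR)-9-(acetyloxy)-5-hydroxy-6,10-dimethyl-3-methylidene-2-oxo-2,3,3a,4,5,8,9,11a-octahydrocyclodeca[b]furan-4-yl (2S,3R)-2,3-dimethyloxirane-2-carboxylate (CNP0299903.2)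
Conditions: NaBH4, CeCl3·7H2O, MeOH, −78 °C
Reagents that add atoms: none
Why: Luche reduction; cerium activation should give clean 1,2-reduction of the enone without conjugate reduction of the methylene lactone. Hydride delivery to the C9 carbonyl held syn to the C8 acyloxy oxygen (chelation model, attack past H8) should place O9 cis to O8, which is 9R.

## Compound list

1 | (4S)-2,2-dimethyl-1,3-dioxolane-4-carbaldehyde, (S)-glyceraldehyde acetonide | O=C[C@@H]1COC(C)(C)O1 | starting material
2 | ethyl 2-[bis(2,2,2-trifluoroethoxy)phosphoryl]propanoate | CCOC(=O)C(C)P(=O)(OCC(F)(F)F)OCC(F)(F)F | starting material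
3 | ethyl (2Z)-3-[(4R)-2,2-dimethyl-1,3-dioxolan-4-yl]-2-methylprop-2-enoate | CCOC(=O)/C(C)=C\[C@@H]1COC(C)(C)O1 | intermediate
4 | (2Z)-3-[(4R)-2,2-dimethyl-1,3-dioxolan-4-yl]-2-methylprop-2-en-1-ol | OC/C(C)=C\[C@@H]1COC(C)(C)O1 | intermediate
5 | (2Z)-3-[(4R)-2,2-dimethyl-1,3-dioxolan-4-yl]-2-methylprop-2-enal | O=C/C(C)=C\[C@@H]1COC(C)(C)O1 | intermediate
6 | 1-[(4R)-4-benzyl-2-sulfanylidene-1,3-thiazolidin-3-yl]ethan-1-one | CC(=O)N1[C@H](Cc2ccccc2)CSC1=S | starting material
7 | trichlorotitanium enolate of 6 | C=C(O[Ti](Cl)(Cl)Cl)N1[C@H](Cc2ccccc2)CSC1=S | intermediate (not isolated)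
8 | (3S,4Z)-1-[(4R)-4-benzyl-2-sulfanylidene-1,3-thiazolidin-3-yl]-5-[(4R)-2,2-dimethyl-1,3-dioxolan-4-yl]-3-hydroxy-4-methylpent-4-en-1-one | O=C(C[C@H](O)/C(C)=C\[C@@H]1COC(C)(C)O1)N1[C@H](Cc2ccccc2)CSC1=S | intermediate
9 | (3S,4Z)-1-[(4R)-4-benzyl-2-sulfanylidene-1,3-thiazolidin-3-yl]-3-[(tert-butyldimethylsilyl)oxy]-5-[(4R)-2,2-dimethyl-1,3-dioxolan-4-yl]-4-methylpent-4-en-1-one | O=C(C[C@H](O[Si](C)(C)C(C)(C)C)/C(C)=C\[C@@H]1COC(C)(C)O1)N1[C@H](Cc2ccccc2)CSC1=S | intermediate
10 | (3S,4Z)-3-[(tert-butyldimethylsilyl)oxy]-5-[(4R)-2,2-dimethyl-1,3-dioxolan-4-yl]-4-methylpent-4-enal | O=CC[C@H](O[Si](C)(C)C(C)(C)C)/C(C)=C\[C@@H]1COC(C)(C)O1 | intermediate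
11 | (4R)-4-[(1Z,3S,5Z)-3-[(tert-butyldimethylsilyl)oxy]-6-iodo-2-methylhepta-1,5-dien-1-yl]-2,2-dimethyl-1,3-dioxolane | C/C(I)=C/C[C@H](O[Si](C)(C)C(C)(C)C)/C(C)=C\[C@@H]1COC(C)(C)O1 | intermediate
12 | (2R,3Z,5S,7Z)-5-[(tert-butyldimethylsilyl)oxy]-8-iodo-4-methylnona-3,7-diene-1,2-diol | C/C(I)=C/C[C@H](O[Si](C)(C)C(C)(C)C)/C(C)=C\[C@@H](O)CO | intermediate
13 | (2R,3Z,5S,7Z)-5-[(tert-butyldimethylsilyl)oxy]-8-iodo-4-methyl-1,2-bis[(triethylsilyl)oxy]nona-3,7-diene | C/C(I)=C/C[C@H](O[Si](C)(C)C(C)(C)C)/C(C)=C\[C@@H](O[Si](CC)(CC)CC)CO[Si](CC)(CC)CC | intermediate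
14 | (2R,3Z,5S,7Z)-5-[(tert-butyldimethylsilyl)oxy]-8-iodo-4-methyl-2-[(triethylsilyl)oxy]nona-3,7-dienal | C/C(I)=C/C[C@H](O[Si](C)(C)C(C)(C)C)/C(C)=C\[C@@H](O[Si](CC)(CC)CC)C=O | intermediate
15 | methyl prop-2-enoate (methyl acrylate) | C=CC(=O)OC | starting material
16 | methyl (4R,5Z,7S,9Z)-7-[(tert-butyldimethylsilyl)oxy]-3-hydroxy-10-iodo-6-methyl-2-methylidene-4-[(triethylsilyl)oxy]undeca-5,9-dienoate, both C3 epimers | C/C(I)=C/C[C@H](O[Si](C)(C)C(C)(C)C)/C(C)=C\[C@@H](O[Si](CC)(CC)CC)C(O)C(=C)C(=O)OC | intermediate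
17 | methyl (2Z,4R,5Z,7S,9Z)-2-(bromomethyl)-7-[(tert-butyldimethylsilyl)oxy]-10-iodo-6-methyl-4-[(triethylsilyl)oxy]undeca-2,5,9-trienoate | C/C(I)=C/C[C@H](O[Si](C)(C)C(C)(C)C)/C(C)=C\[C@@H](O[Si](CC)(CC)CC)/C=C(\CBr)C(=O)OC | intermediate
18 | ethane-1,2-diol | OCCO | starting material
19 | methyl (2E,4R,5Z,7S,9Z)-7-[(tert-butyldimethylsilyl)oxy]-2-[(2-hydroxyethoxy)methyl]-10-iodo-6-methyl-4-[(triethylsilyl)oxy]undeca-2,5,9-trienoate | C/C(I)=C/C[C@H](O[Si](C)(C)C(C)(C)C)/C(C)=C\[C@@H](O[Si](CC)(CC)CC)/C=C(\COCCO)C(=O)OC | intermediate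
20 | methyl (2E,4R,5Z,7S,9Z)-7-[(tert-butyldimethylsilyl)oxy]-10-iodo-6-methyl-2-[(2-oxoethoxy)methyl]-4-[(triethylsilyl)oxy]undeca-2,5,9-trienoate | C/C(I)=C/C[C@H](O[Si](C)(C)C(C)(C)C)/C(C)=C\[C@@H](O[Si](CC)(CC)CC)/C=C(\COCC=O)C(=O)OC | intermediate
21 | methyl (3E,5R,6Z,8S,10Z)-8-[(tert-butyldimethylsilyl)oxy]-12-hydroxy-7,11-dimethyl-5-[(triethylsilyl)oxy]-1-oxacyclotrideca-3,6,10-triene-3-carboxylate, both C12 epimers | OC1COC/C(C(=O)OC)=C\[C@H](O[Si](CC)(CC)CC)/C=C(/C)[C@@H](O[Si](C)(C)C(C)(C)C)C/C=C1/C | intermediate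
22 | methyl (3E,5R,6Z,8S,10Z)-8-[(tert-butyldimethylsilyl)oxy]-7,11-dimethyl-12-oxo-5-[(triethylsilyl)oxy]-1-oxacyclotrideca-3,6,10-triene-3-carboxylate | O=C1COC/C(C(=O)OC)=C\[C@H](O[Si](CC)(CC)CC)/C=C(/C)[C@@H](O[Si](C)(C)C(C)(C)C)C/C=C1/C | intermediate
23 | lithium enolate of 22 (C8=C9, lithium on O9) | [Li]O/C1=C\OC/C(C(=O)OC)=C\[C@H](O[Si](CC)(CC)CC)/C=C(/C)[C@@H](O[Si](C)(C)C(C)(C)C)C/C=C1/C | intermediate (not isolated)
24 | methyl 2-[(1R,2R,3Z,5S,7Z,10S)-5-[(tert-butyldimethylsilyl)oxy]-10-hydroxy-4,8-dimethyl-9-oxo-2-[(triethylsilyl)oxy]cyclodeca-3,7-dien-1-yl]prop-2-enoate | CC[Si](CC)(CC)O[C@@H]1/C=C(/C)[C@@H](O[Si](C)(C)C(C)(C)C)C/C=C(/C)C(=O)[C@@H](O)[C@H]1C(=C)C(=O)OC | intermediate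
25 | (2E)-2-methylbut-2-enoic acid (tiglic acid) | C/C=C(\C)C(=O)O | starting material
26 | (2E)-2-methylbut-2-en-1-ol | C/C=C(\C)CO | intermediate
27 | [(2R,3R)-2,3-dimethyloxiran-2-yl]methanol | OC[C@@]1(C)O[C@@H]1C | intermediate
28 | (2S,3R)-2,3-dimethyloxirane-2-carboxylic acid | OC(=O)[C@@]1(C)O[C@@H]1C | intermediate
29 | (2S,3R)-2,3-dimethyloxirane-2-carboxylic 2,4,6-trichlorobenzoic anhydride | O=C(OC(=O)[C@@]1(C)O[C@@H]1C)c1c(Cl)cc(Cl)cc1Cl | intermediate (not isolated)
30 | methyl 2-[(1R,2R,3Z,5S,7Z,10S)-5-[(tert-butyldimethylsilyl)oxy]-10-{[(2S,3R)-2,3-dimethyloxirane-2-carbonyl]oxy}-4,8-dimethyl-9-oxo-2-[(triethylsilyl)oxy]cyclodeca-3,7-dien-1-yl]prop-2-enoate | CC[Si](CC)(CC)O[C@@H]1/C=C(/C)[C@@H](O[Si](C)(C)C(C)(C)C)C/C=C(/C)C(=O)[C@@H](OC(=O)[C@@]2(C)O[C@@H]2C)[C@H]1C(=C)C(=O)OC | intermediate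
31 | methyl 2-[(1S,2R,3Z,5S,7Z,10S)-10-{[(2S,3R)-2,3-dimethyloxirane-2-carbonyl]oxy}-2,5-dihydroxy-4,8-dimethyl-9-oxocyclodeca-3,7-dien-1-yl]prop-2-enoate | O[C@@H]1/C=C(/C)[C@@H](O)C/C=C(/C)C(=O)[C@@H](OC(=O)[C@@]2(C)O[C@@H]2C)[C@H]1C(=C)C(=O)OC | intermediate (not isolated)
32 | (3aS,4S,6Z,9S,10Z,11aR)-9-hydroxy-6,10-dimethyl-3-methylidene-2,5-dioxo-2,3,3a,4,5,8,9,11a-octahydrocyclodeca[b]furan-4-yl (2S,3R)-2,3-dimethyloxirane-2-carboxylate | C=C1C(=O)O[C@@H]2/C=C(/C)[C@@H](O)C/C=C(/C)C(=O)[C@@H](OC(=O)[C@@]3(C)O[C@@H]3C)[C@@H]12 | intermediate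
33 | (3aS,4S,6Z,9S,10Z,11aR)-9-(acetyloxy)-6,10-dimethyl-3-methylidene-2,5-dioxo-2,3,3a,4,5,8,9,11a-octahydrocyclodeca[b]furan-4-yl (2S,3R)-2,3-dimethyloxirane-2-carboxylate | C=C1C(=O)O[C@@H]2/C=C(/C)[C@@H](OC(C)=O)C/C=C(/C)C(=O)[C@@H](OC(=O)[C@@]3(C)O[C@@H]3C)[C@@H]12 | intermediate
34 | (3aS,4S,5R,6Z,9S,10Z,11aR)-9-(acetyloxy)-5-hydroxy-6,10-dimethyl-3-methylidene-2-oxo-2,3,3a,4,5,8,9,11a-octahydrocyclodeca[b]furan-4-yl (2S,3R)-2,3-dimethyloxirane-2-carboxylate | C=C1C(=O)O[C@@H]2/C=C(/C)[C@@H](OC(C)=O)C/C=C(/C)[C@@H](O)[C@@H](OC(=O)[C@@]3(C)O[C@@H]3C)[C@@H]12 | target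

## Step count and least certain steps

Total: 24 steps. Longest linear sequence: 21 steps (steps 1–17 and 21–24); acid 28 is made in 3 steps (18–20) and joins at step 21.

**Step 17 (key step).** Three processes may defeat it:
- The enolate may rearrange by the [3,3] or [1,2] path, or not at all, because a ketone enolate is a weaker [2,3] donor than an ester enolate.
- The C8 alkoxide may close onto the C12 ester before the quench.
- The envelope may fold with C9 endo or on the other face of C7, giving poor diastereoselectivity.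

Fallback, setting out from 17 and returning at 24: C7–C8 is made by a Barbier allylation and the ten-membered ring is closed afterwards.
- Indium-mediated allylation of [(4-methoxybenzyl)oxy]acetaldehyde with 17 (In, THF/H2O) should attack through C7 in a chair and give the syn homoallylic alcohol F1.
- DDQ frees the diol F2.
- TEMPO with PhI(OAc)2 oxidises the primary hydroxyl to the α-hydroxy aldehyde F3.
- Intramolecular Nozaki–Hiyama–Kishi coupling (CrCl2, NiCl2 cat.) of the C10 iodide with C9 closes the ring to the cyclic diol F4.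
- MnO2 oxidises only the allylic C9 hydroxyl and gives 24.

**Step 11.** Epimerisation at C6, or migration of the C4=C5 double bond into conjugation, may occur during the slow amine-catalysed reaction, because H6 of 14 is both α to the aldehyde and allylic. Fallback, setting out from 14 and returning at 16: methyl propiolate is hydroaluminated with DIBAL-H and N-methylmorpholine N-oxide (THF, 0 °C) to the α-(methoxycarbonyl)vinylalane, which adds to 14 within hours without an amine base. This vinylalumination gives 16 directly and makes no compound outside the list (F0).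

**Step 13.** The diol may attack at C7 instead of C13 (SN2′, giving the branched ether), or silver-assisted ionisation may cost the C6 silyl ether. Fallback, setting out from 17 and returning at 20:
- KOAc in DMF displaces bromide at C13 to give the allylic acetate F5.
- K2CO3 in MeOH gives the allylic alcohol F6.
- Rh2(OAc)4-catalysed O–H insertion of 2-diazo-N-methoxy-N-methylacetamide gives the ether amide F7.
- Cp2Zr(H)Cl reduces the amide to aldehyde 20.

**Step 15.** Oligomerisation or reduction of the aldehyde may outrun the slow oxidative addition of the hindered trisubstituted iodide. Fallback, setting out from 16 and returning at 22: C9–C10 is made between two molecules and the ring is closed at the ether.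
- Nozaki–Hiyama–Kishi coupling of 16 with excess [(4-methoxybenzyl)oxy]acetaldehyde gives the diol F8.
- MnO2 oxidises the C9 allylic alcohol to the enone F9.
- NBS with Me2S converts the remaining carbinol to the allylic bromide F10.
- DDQ removes the 4-methoxybenzyl group to give the hydroxy ketone F11.
- Ag2O under high dilution closes the thirteen-membered ether 22.

**Step 22.** Lactonisation may stay incomplete (the C6 hydroxyl must reach a conjugated methyl ester across a trans ring fusion), fluoride may open the epoxide, or the acyl group may shift from O8 to O6. Fallback, setting out from 30 and returning at 32: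
- Me3SnOH (1,2-dichloroethane, 70 °C) cleaves the unhindered methyl ester to the acid F12.
- HF·pyridine gives the dihydroxy acid F13.
- Carboxyl activation with 2-methyl-6-nitrobenzoic anhydride and DMAP closes the γ-lactone 32.

**Step 24.** Facial selectivity at C9 may be poor, since the ring conformation rather than the C8 ester may decide the face. Conjugate reduction of the methylene lactone and acyl shift from O8 to the new O9 are further risks. Fallback, setting out from 33 and returning at 34: if the reduction gives mainly the C9 epimer F14, a Mitsunobu reaction with chloroacetic acid (PPh3, DIAD) inverts C9 to the chloroacetate F15, and thiourea with NaHCO3 removes the chloroacetyl group selectively to give 34.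

## Further compounds

F1 | step 17 | open-chain Barbier adduct: methyl 2-methylidene ester with C8 hydroxyl, C9 4-methoxybenzyl ether, C6 triethylsilyl ether, C3 tert-butyldimethylsilyl ether and C10 vinyl iodide | C/C(I)=C/C[C@H](O[Si](C)(C)C(C)(C)C)/C(C)=C\[C@@H](O[Si](CC)(CC)CC)[C@H](C(=C)C(=O)OC)[C@H](O)COCc1ccc(OC)cc1
F2 | step 17 | open-chain C8,C9 diol from F1 | C/C(I)=C/C[C@H](O[Si](C)(C)C(C)(C)C)/C(C)=C\[C@@H](O[Si](CC)(CC)CC)[C@H](C(=C)C(=O)OC)[C@H](O)CO
F3 | step 17 | open-chain C8 hydroxy C9 aldehyde from F2 | C/C(I)=C/C[C@H](O[Si](C)(C)C(C)(C)C)/C(C)=C\[C@@H](O[Si](CC)(CC)CC)[C@H](C(=C)C(=O)OC)[C@H](O)C=O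
F4 | step 17 | ten-membered C8,C9 diol (both C9 epimers) | CC[Si](CC)(CC)O[C@@H]1/C=C(/C)[C@@H](O[Si](C)(C)C(C)(C)C)C/C=C(/C)C(O)[C@@H](O)[C@H]1C(=C)C(=O)OC
F0 | step 11 | none | none
F5 | step 13 | methyl (2E,4R,5Z,7S,9Z)-2-(acetoxymethyl)-7-[(tert-butyldimethylsilyl)oxy]-10-iodo-6-methyl-4-[(triethylsilyl)oxy]undeca-2,5,9-trienoate | C/C(I)=C/C[C@H](O[Si](C)(C)C(C)(C)C)/C(C)=C\[C@@H](O[Si](CC)(CC)CC)/C=C(\COC(C)=O)C(=O)OC
F6 | step 13 | methyl (2E,4R,5Z,7S,9Z)-7-[(tert-butyldimethylsilyl)oxy]-2-(hydroxymethyl)-10-iodo-6-methyl-4-[(triethylsilyl)oxy]undeca-2,5,9-trienoate | C/C(I)=C/C[C@H](O[Si](C)(C)C(C)(C)C)/C(C)=C\[C@@H](O[Si](CC)(CC)CC)/C=C(\CO)C(=O)OC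
F7 | step 13 | C13 ether of F6 with N-methoxy-N-methylglycolamide | C/C(I)=C/C[C@H](O[Si](C)(C)C(C)(C)C)/C(C)=C\[C@@H](O[Si](CC)(CC)CC)/C=C(\COCC(=O)N(C)OC)C(=O)OC
F8 | step 15 | open-chain C7,C9 diol with C8 4-methoxybenzyl ether (epimers at C7 and C9) | COc1ccc(COCC(O)/C(C)=C\C[C@H](O[Si](C)(C)C(C)(C)C)/C(C)=C\[C@@H](O[Si](CC)(CC)CC)C(O)C(=C)C(=O)OC)cc1
F9 | step 15 | open-chain C9 enone with C7 carbinol and C8 4-methoxybenzyl ether | COc1ccc(COCC(=O)/C(C)=C\C[C@H](O[Si](C)(C)C(C)(C)C)/C(C)=C\[C@@H](O[Si](CC)(CC)CC)C(O)C(=C)C(=O)OC)cc1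
F10 | step 15 | open-chain C9 enone with C13 bromide and C8 4-methoxybenzyl ether | COc1ccc(COCC(=O)/C(C)=C\C[C@H](O[Si](C)(C)C(C)(C)C)/C(C)=C\[C@@H](O[Si](CC)(CC)CC)/C=C(\CBr)C(=O)OC)cc1
F11 | step 15 | open-chain C8 hydroxy C9 ketone with C13 bromide | OCC(=O)/C(C)=C\C[C@H](O[Si](C)(C)C(C)(C)C)/C(C)=C\[C@@H](O[Si](CC)(CC)CC)/C=C(\CBr)C(=O)OC
F12 | step 22 | C12 carboxylic acid of 30 | CC[Si](CC)(CC)O[C@@H]1/C=C(/C)[C@@H](O[Si](C)(C)C(C)(C)C)C/C=C(/C)C(=O)[C@@H](OC(=O)[C@@]2(C)O[C@@H]2C)[C@H]1C(=C)C(=O)O
F13 | step 22 | C3,C6 dihydroxy C12 acid | O[C@@H]1/C=C(/C)[C@@H](O)C/C=C(/C)C(=O)[C@@H](OC(=O)[C@@]2(C)O[C@@H]2C)[C@H]1C(=C)C(=O)O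
F14 | step 24 | C9 epimer of 34 | C=C1C(=O)O[C@@H]2/C=C(/C)[C@@H](OC(C)=O)C/C=C(/C)[C@H](O)[C@@H](OC(=O)[C@@]3(C)O[C@@H]3C)[C@@H]12
F15 | step 24 | 9-O-chloroacetate of 34 | C=C1C(=O)O[C@@H]2/C=C(/C)[C@@H](OC(C)=O)C/C=C(/C)[C@@H](OC(=O)CCl)[C@@H](OC(=O)[C@@]3(C)O[C@@H]3C)[C@@H]12
A1 | alternative 1 | ten-membered α-methylene lactone with C3 acetate, C9 tert-butyldimethylsilyl ether and C8 4-methoxybenzyl ether | C=C1C(=O)O[C@@H]2/C=C(/C)[C@@H](OC(C)=O)C/C=C(/C)[C@@H](O[Si](C)(C)C(C)(C)C)[C@@H](OCc3ccc(OC)cc3)[C@@H]12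
A2 | alternative 2 | ten-membered C3 allylic alcohol with C6 and C9 tert-butyldimethylsilyl ethers, C8 4-methoxybenzyl ether and a 3-silyloxyprop-1-en-2-yl group on C7 | CC(C)(C)[Si](C)(C)O[C@@H]1/C=C(/C)[C@@H](O)C/C=C(/C)[C@@H](O[Si](C)(C)C(C)(C)C)[C@@H](OCc2ccc(OC)cc2)[C@H]1C(=C)CO[Si](C)(C)C(C)(C)C
A3 | alternative 3 | ten-membered C9 ketone with C6 4-methoxybenzyl ether, C3 methoxymethyl ether and a 2-silyloxyethyl chain on C7 | COc1ccc(CO[C@@H]2/C=C(/C)[C@@H](OCOC)C/C=C(/C)C(=O)C[C@H]2CCO[Si](C)(C)C(C)(C)C)cc1
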